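The runs were generated by integration on assumed constants; the scatter is artificial.

Slowness is the first impression: the maple flask, at 10 °C, shows 1.7% target after 120 min. The birch flask, at 25 °C, is the flask asked about, and it has been followed for 6.00 h.

| setting | birch | maple | flask |
|---|---|---|---|
| substrate | 0.20 M | 0.30 M | 0.20 M |
| temperature | 25 °C | 10 °C | 25 °C |
| remark | the very flask that is asked about, followed so far | run made earlier |  |
| time |  |  | 10 h |

| birch: time / h | birch: target / % | maple: time / min | maple: target / % |
|---|---|---|---|
| 1.00 | 11.4 | 6.00 | 0.2 |
| 2.00 | 18.4 | 20.0 | 0 |
| 3.00 | 18.7 | 30.0 | 0.4 |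
| 4.00 | 18.0 | 50.0 | 0.8 |
| 5.00 | 17.2 | 80.0 | 0.1 |
| 6.00 | 17.2 | 120 | 1.7 |

(readings scatter by 0.5 percentage points)

- grey: at 10 h take out 90% of the target then present, then wait 5.0 h
- blue: at 10 h raise the temperature by 10 K, then wait 5.0 h
- teal: at 10 h add substrate, 50.0% of the amount charged, then wait 5.0 h
- ochre: change nothing and wait 5.0 h more

- removed target is counted in
- the analysis behind the earlier runs scatters by 0.5 percentage points, standard deviation
- additions bring no volume worth counting

- target, in percent of the substrate first charged, at 10 h
- what to do for the largest gain in target; "none" if nothing gains more than 2 percentage points (grey / blue / teal / ochre / none)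
- target present, with what was taken out counted in, in percent of the substrate first charged, after blue
- target present, with what was taken out counted in, in percent of the substrate first charged, after ochre

Two chemists dispute the birch flask. The first holds a rate view. From the maple flask to the birch flask, the early climb, target over time, grows by a factor 13.4. That is a rough reading, since the maple figure stands close to its scatter. It corresponds to an apparent activation energy E of 121 kJ mol⁻¹, so the rise in blue speeds the climb by a factor 4.91. Heat, she says, is the lever.

The second holds a ceiling view. The later birch readings average 17.8%, and he calls that a wall.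

My own reckoning sets the two against each other. The birch plateau divided by the birch early climb gives 1.56 h. This is the stop time t_s: the time the birch climb, held at its early pace, takes to reach the birch plateau. It is a scale read from scattered readings, and it does not say that the flask has reached equilibrium. Well short of it I read the climb, and well past it the plateau.

With the same plateau, the maple flask has a stop time of 20.9 h, later than its last reading. So the maple run shows climb and says nothing about a plateau. The birch flask at 10 h stands 6.41 stop times out, so I expect about the plateau, and nothing from waiting. After the rise, the stop time for that plateau is 0.318 h, shorter than the wait. So a gain from blue has to be a moved plateau, and one plateau at one temperature gives no measure of that.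

The forecast takes the ceiling side, with 17% now, 16.8% after ochre, 17% after blue and grey as best, holding that “Heating therefore speeds things up but moves the plateau by an unknown, probably small, amount”.

The flask gives 15.7% now and 16.1% after ochre, a gain of 0.4 percentage points. Grey gains 12 points, teal 8.9 points, and blue gains 21 points, reaching 37.0%, so the best choice is blue.

    substrate → intermediate (k = 0.530 h⁻¹, Ea = 104 kJ mol⁻¹)
    intermediate ⇌ target (K = 4.70, k = 1.20 h⁻¹, Ea = 88.0 kJ mol⁻¹, ΔH = 0 kJ mol⁻¹)
    intermediate ⇌ isomer of the product A (K = 2.30, k = 0.590 h⁻¹, Ea = 101 kJ mol⁻¹, ΔH = −69.0 kJ mol⁻¹)
    substrate ⇌ dormant form (K = 2.00, k = 0.110 h⁻¹, Ea = 105 kJ mol⁻¹, ΔH = −62.0 kJ mol⁻¹)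
    target ⇌ isomer of the product B (K = 3.90, k = 0.730 h⁻¹, Ea = 102 kJ mol⁻¹, ΔH = −88.0 kJ mol⁻¹)
    (constants at 25 °C)

The ceiling view keeps its region at the held temperature: the answer stays within 5 points of itself from at least 1.25 h to at least 80 h. Blue's plateau moved. Reckoned for 37.0% with the heated climb, the stop time is 0.660 h, shorter than the wait. The neighbouring flask, kept at 50 °C, takes the same reckoning: its climb is faster by a factor 44.3, and its 65.8% gives a stop time of 0.130 h, shorter than 10 h. In that flask, target holds 65.8% of the charge, and isomer of the product A holds 3.74%.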